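**Retrosynthetic overview**
1. The target comes from its bis(O-benzyl) ether by one global hydrogenolysis.
2. Key step: the central tetrasubstituted resorcinol ring is built, not functionalised. A Danheiser benzannulation joins a 3-(arylethyl)cyclobutenone and a methyl ynol ether MeO–C≡C–CH2Ar. One operation fixes OH versus OMe, the benzyl group between them, and the arylethyl chain para to it.
3. The cyclobutenone comes from a homopropargyl arene and dichloroketene ([2+2], then dechlorination). The alkyne comes from 2-(benzyloxy)benzyl bromide and lithiated TMS-propyne.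
4. The ynol ether comes from lithium methoxyacetylide (trichloroethylene plus methoxide, then n-BuLi) and 4-(benzyloxy)benzyl chloride.
5. Ring order: both outer phenol rings are bought, the sacrificial four-membered ring is formed first, and the central benzene ring is formed last.

Assumption: the SMILES has no stereocentre, stereogenic double bond or axis. The target is therefore achiral and "single enantiomer" needs no stereocontrol.

**Step 1**
Reactants: 1 1-(benzyloxy)-2-(bromomethyl)benzene; 2 trimethyl(prop-1-yn-1-yl)silane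
Product: 5 1-(benzyloxy)-2-(but-3-yn-1-yl)benzene, via [3-(trimethylsilyl)prop-2-yn-1-yl]lithium 3 (not isolated), via {4-[2-(benzyloxy)phenyl]but-1-yn-1-yl}trimethylsilane 4 (not isolated)
Conditions: 2, n-BuLi, THF, −78 °C, 1 h; add 1, −78 °C → rt; then MeOH, K2CO3 (cat.), rt
Reagents that add atoms: none
Why: Propargylic lithiation and SN2 alkylation of the benzylic bromide form the C–C bond at the propargylic terminus (the silyl cap suppresses allene formation), and K2CO3-catalysed methanolysis (protodesilylation) then frees the terminal alkyne without touching the aryl benzyl ether; no stereocentre is formed.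

**Step 2**
Reactants: 5 1-(benzyloxy)-2-(but-3-yn-1-yl)benzene
Product: 6 3-{2-[2-(benzyloxy)phenyl]ethyl}-4,4-dichlorocyclobut-2-en-1-one
Conditions: Cl3CCOCl (slow addition), Zn–Cu, Et2O–DME 4:1, rt → 35 °C
Reagents that add atoms: trichloroacetyl chloride, ClC(Cl)(Cl)C(Cl)=O
Why: In this ketene–alkyne [2+2] cycloaddition the terminal alkyne carbon attacks the carbonyl carbon of in situ dichloroketene, so only the 3-substituted 4,4-dichlorocyclobutenone forms, with DME sequestering ZnCl2; no stereocentre is formed.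

**Step 3**
Reactants: 6 3-{2-[2-(benzyloxy)phenyl]ethyl}-4,4-dichlorocyclobut-2-en-1-one
Product: 7 3-{2-[2-(benzyloxy)phenyl]ethyl}cyclobut-2-en-1-one
Conditions: Zn dust, AcOH, TMEDA, EtOH, 0 °C → rt
Reagents that add atoms: none
Why: Zinc-mediated reductive dechlorination of the α,α-dichloroketone through zinc enolates, buffered by TMEDA/AcOH, removes both chlorines without reducing or shifting the strained enone C=C, and the benzyl ether is inert.

**Step 4**
Reactants: 8 trichloroethylene; 9 1-(benzyloxy)-4-(chloromethyl)benzene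
Product: 12 1-(benzyloxy)-4-(3-methoxyprop-2-yn-1-yl)benzene, via (E)-1,2-dichloro-1-methoxyethene 10 (not isolated), via lithium methoxyacetylide 11 (not isolated)
Conditions: 8, KOMe (1.0 equiv), THF, −50 °C → rt; n-BuLi (2.0 equiv), −78 → −40 °C; 9 (0.7 equiv), DMPU, Bu4NI (10 mol %), −78 °C → rt; Et3N-deactivated silica
Reagents that add atoms: potassium methoxide, [K+].[O-]C
Why: Net vinylic substitution of trichloroethylene by methoxide, then dehydrochlorination and Cl/Li exchange with n-BuLi, gives an amine-free and alkoxide-free lithium alkoxyacetylide that is SN2-alkylated at carbon by the activated benzylic halide; the methyl ynol ether has no β-hydrogen and so cannot undergo retro-ene loss on later heating.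

**Step 5**
Reactants: 7 3-{2-[2-(benzyloxy)phenyl]ethyl}cyclobut-2-en-1-one; 12 1-(benzyloxy)-4-(3-methoxyprop-2-yn-1-yl)benzene
Product: 17 2-[4-(benzyloxy)benzyl]-5-{2-[2-(benzyloxy)phenyl]ethyl}-3-methoxyphenol, via vinylketene 5-[2-(benzyloxy)phenyl]-3-methylidenepent-1-en-1-one 13 (not isolated), via racemic 2-[4-(benzyloxy)benzyl]-4-{4-[2-(benzyloxy)phenyl]but-1-en-2-yl}-3-methoxycyclobut-2-en-1-one 14 (not isolated), via dienylketene (3E)-2-[4-(benzyloxy)benzyl]-7-[2-(benzyloxy)phenyl]-3-methoxy-5-methylidenehepta-1,3-dien-1-one 15 (not isolated), via 2-[4-(benzyloxy)benzyl]-5-{2-[2-(benzyloxy)phenyl]ethyl}-3-methoxycyclohexa-2,4-dien-1-one 16 (not isolated)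
Conditions: 7 (1.0 equiv), 12 (1.3 equiv), degassed toluene (0.5 M), sealed tube, 80 °C then 110 °C
Reagents that add atoms: none
Why: This is the Danheiser benzannulation, a fully atom-economical cascade (4π opening of 7 to 13, [2+2] in which the nucleophilic β-carbon of the ynol ether bonds to the ketene carbonyl carbon to give 14, 4π opening to 15, 6π closure to 16, tautomerisation) that places the benzyl group between the new OH and the OMe and the arylethyl chain para to it; the transient stereocentre of 14 vanishes on aromatisation, and excess 12 keeps the ketene from acylating the product phenol.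

**Step 6**
Reactants: 17 2-[4-(benzyloxy)benzyl]-5-{2-[2-(benzyloxy)phenyl]ethyl}-3-methoxyphenol
Product: 18 2-(4-hydroxybenzyl)-5-[2-(2-hydroxyphenyl)ethyl]-3-methoxyphenol (CNP0353999.0)
Conditions: H2 (1 atm), 10% Pd/C, EtOAc–EtOH, rt
Reagents that add atoms: none
Why: Catalytic hydrogenolysis cleaves both aryl benzyl ethers at the O–CH2Ph bond, while the methyl ether, the diarylmethane CH2 and the bibenzyl chain are inert under these mild conditions; the product is achiral.

**Compound list**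
1 | 1-(benzyloxy)-2-(bromomethyl)benzene | BrCc1ccccc1OCc1ccccc1 | starting material
2 | trimethyl(prop-1-yn-1-yl)silane | CC#C[Si](C)(C)C | starting material
3 | [3-(trimethylsilyl)prop-2-yn-1-yl]lithium | [Li]CC#C[Si](C)(C)C | intermediate
4 | {4-[2-(benzyloxy)phenyl]but-1-yn-1-yl}trimethylsilane | C[Si](C)(C)C#CCCc1ccccc1OCc1ccccc1 | intermediate
5 | 1-(benzyloxy)-2-(but-3-yn-1-yl)benzene | C#CCCc1ccccc1OCc1ccccc1 | intermediate
6 | 3-{2-[2-(benzyloxy)phenyl]ethyl}-4,4-dichlorocyclobut-2-en-1-one | O=C1C=C(CCc2ccccc2OCc2ccccc2)C1(Cl)Cl | intermediate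
7 | 3-{2-[2-(benzyloxy)phenyl]ethyl}cyclobut-2-en-1-one | O=C1C=C(CCc2ccccc2OCc2ccccc2)C1 | intermediate
8 | trichloroethylene | ClC=C(Cl)Cl | starting material
9 | 1-(benzyloxy)-4-(chloromethyl)benzene | ClCc1ccc(OCc2ccccc2)cc1 | starting material
10 | (E)-1,2-dichloro-1-methoxyethene | CO/C(Cl)=C\Cl | intermediate
11 | lithium methoxyacetylide | [Li]C#COC | intermediate
12 | 1-(benzyloxy)-4-(3-methoxyprop-2-yn-1-yl)benzene | COC#CCc1ccc(OCc2ccccc2)cc1 | intermediate
13 | 5-[2-(benzyloxy)phenyl]-3-methylidenepent-1-en-1-one (vinylketene) | O=C=CC(=C)CCc1ccccc1OCc1ccccc1 | intermediate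
14 | 2-[4-(benzyloxy)benzyl]-4-{4-[2-(benzyloxy)phenyl]but-1-en-2-yl}-3-methoxycyclobut-2-en-1-one (racemic, transient) | COC1=C(Cc2ccc(OCc3ccccc3)cc2)C(=O)C1C(=C)CCc1ccccc1OCc1ccccc1 | intermediate
15 | (3E)-2-[4-(benzyloxy)benzyl]-7-[2-(benzyloxy)phenyl]-3-methoxy-5-methylidenehepta-1,3-dien-1-one (dienylketene) | O=C=C(Cc1ccc(OCc2ccccc2)cc1)/C(OC)=C\C(=C)CCc1ccccc1OCc1ccccc1 | intermediate
16 | 2-[4-(benzyloxy)benzyl]-5-{2-[2-(benzyloxy)phenyl]ethyl}-3-methoxycyclohexa-2,4-dien-1-one | O=C1CC(CCc2ccccc2OCc2ccccc2)=CC(OC)=C1Cc1ccc(OCc2ccccc2)cc1 | intermediate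
17 | 2-[4-(benzyloxy)benzyl]-5-{2-[2-(benzyloxy)phenyl]ethyl}-3-methoxyphenol | COc1cc(CCc2ccccc2OCc2ccccc2)cc(O)c1Cc1ccc(OCc2ccccc2)cc1 | intermediate
18 | 2-(4-hydroxybenzyl)-5-[2-(2-hydroxyphenyl)ethyl]-3-methoxyphenol (achiral) | COc1cc(CCc2ccccc2O)cc(O)c1Cc1ccc(O)cc1 | target

**Total step count:** 6. **Longest linear sequence:** 5 (steps 1, 2, 3, 5, 6). Step 4 is the convergent branch.

**Three steps most likely to fail, with fallbacks**

**Step 5 (benzannulation).** The risks are vinylketene oligomerisation, O-acylation of the product phenol, and thermal drift of the propargylic/benzylic ynol ether. The fallback drops the pericyclic cascade and builds the same ring by an ionic Michael–Claisen resorcylate synthesis. It sets out from alkyne 5 and comes back at 17.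
- Alkyne 5 is deprotonated (n-BuLi, THF, −78 °C) to lithium 4-[2-(benzyloxy)phenyl]but-1-yn-1-ide F1.
- In the presence of BF3·OEt2, F1 is acylated by commercial methyl 3-[4-(benzyloxy)phenyl]propanoate F2. This gives 1-[4-(benzyloxy)phenyl]-7-[2-(benzyloxy)phenyl]hept-4-yn-3-one F3.
- Dimethyl malonate with NaOMe in refluxing MeOH adds to the ynone β-carbon. The ketone α′-carbon then closes onto one malonate ester, and tautomerisation gives methyl 3-[4-(benzyloxy)benzyl]-6-{2-[2-(benzyloxy)phenyl]ethyl}-2,4-dihydroxybenzoate F4.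
- MeI (1 equiv), K2CO3 and acetone methylate only the 4-OH, because the 2-OH is chelated to the ester. The product is methyl 3-[4-(benzyloxy)benzyl]-6-{2-[2-(benzyloxy)phenyl]ethyl}-2-hydroxy-4-methoxybenzoate F5.
- KOH in aqueous DMSO at 110 °C saponifies F5 to 3-[4-(benzyloxy)benzyl]-6-{2-[2-(benzyloxy)phenyl]ethyl}-2-hydroxy-4-methoxybenzoic acid F6. On acidification and warming F6 decarboxylates to 17.

**Step 4 (methyl ynol ether).** The risks are sluggish or unselective alkylation, base-induced propargyl-to-allenyl isomerisation, and hydration on purification. The fallback replaces the alkoxyalkyne with a siloxyalkyne made by ester homologation, and swaps the roles of the two ring oxygens. It sets out from cyclobutenone 7 and comes back at 17.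
- Commercial ethyl [4-(benzyloxy)phenyl]acetate F7 is treated with LiCHBr2 (CH2Br2, LiTMP, THF, −78 °C). This gives lithium 3-[4-(benzyloxy)phenyl]-1,1-dibromoprop-1-en-2-olate F8.
- n-BuLi triggers Br/Li exchange and Kowalski rearrangement to lithium 3-[4-(benzyloxy)phenyl]prop-1-yn-1-olate F9.
- TIPSCl silylates F9 on oxygen to ({3-[4-(benzyloxy)phenyl]prop-1-yn-1-yl}oxy)tri(propan-2-yl)silane F10.
- Heating F10 with 7 (toluene, 80 → 110 °C) gives 2-[4-(benzyloxy)benzyl]-5-{2-[2-(benzyloxy)phenyl]ethyl}-3-[(triisopropylsilyl)oxy]phenol F11.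
- MeI and K2CO3 in acetone methylate the annulation-derived OH. The product is {2-[4-(benzyloxy)benzyl]-5-{2-[2-(benzyloxy)phenyl]ethyl}-3-methoxyphenoxy}tri(propan-2-yl)silane F12.
- TBAF in THF frees the alkyne-derived oxygen. Apart from its O-substituents the ring is symmetric about the C2–C5 axis, so the product is 17.

**Step 3 (dechlorination to the sensitive cyclobutenone).** The risks are incomplete or over-reduction, C=C migration and polymerisation. The fallback avoids any halogenated intermediate and any reduction by using a Ghosez keteniminium [2+2]. It sets out from alkyne 5 and comes back at 7, skipping 6.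
- N,N-dimethylacetamide, Tf2O and 2,4,6-collidine in refluxing 1,2-dichloroethane give N,N-dimethylketeniminium triflate F13.
- F13 cycloadds to 5 with the same regiochemistry. This gives N-(3-{2-[2-(benzyloxy)phenyl]ethyl}cyclobut-2-en-1-ylidene)-N-methylmethanaminium triflate F14.
- Aqueous NaHCO3 hydrolyses F14 to 7.

**Further compounds**
F1 | step 5 | lithium 4-[2-(benzyloxy)phenyl]but-1-yn-1-ide | [Li]C#CCCc1ccccc1OCc1ccccc1
F2 | step 5 | methyl 3-[4-(benzyloxy)phenyl]propanoate | COC(=O)CCc1ccc(OCc2ccccc2)cc1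
F3 | step 5 | 1-[4-(benzyloxy)phenyl]-7-[2-(benzyloxy)phenyl]hept-4-yn-3-one | O=C(CCc1ccc(OCc2ccccc2)cc1)C#CCCc1ccccc1OCc1ccccc1
F4 | step 5 | methyl 3-[4-(benzyloxy)benzyl]-6-{2-[2-(benzyloxy)phenyl]ethyl}-2,4-dihydroxybenzoate | COC(=O)c1c(O)c(Cc2ccc(OCc3ccccc3)cc2)c(O)cc1CCc1ccccc1OCc1ccccc1
F5 | step 5 | methyl 3-[4-(benzyloxy)benzyl]-6-{2-[2-(benzyloxy)phenyl]ethyl}-2-hydroxy-4-methoxybenzoate | COC(=O)c1c(O)c(Cc2ccc(OCc3ccccc3)cc2)c(OC)cc1CCc1ccccc1OCc1ccccc1
F6 | step 5 | 3-[4-(benzyloxy)benzyl]-6-{2-[2-(benzyloxy)phenyl]ethyl}-2-hydroxy-4-methoxybenzoic acid | OC(=O)c1c(O)c(Cc2ccc(OCc3ccccc3)cc2)c(OC)cc1CCc1ccccc1OCc1ccccc1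
F7 | step 4 | ethyl [4-(benzyloxy)phenyl]acetate | CCOC(=O)Cc1ccc(OCc2ccccc2)cc1
F8 | step 4 | lithium 3-[4-(benzyloxy)phenyl]-1,1-dibromoprop-1-en-2-olate | [Li]OC(Cc1ccc(OCc2ccccc2)cc1)=C(Br)Br
F9 | step 4 | lithium 3-[4-(benzyloxy)phenyl]prop-1-yn-1-olate | [Li]OC#CCc1ccc(OCc2ccccc2)cc1
F10 | step 4 | ({3-[4-(benzyloxy)phenyl]prop-1-yn-1-yl}oxy)tri(propan-2-yl)silane | CC(C)[Si](OC#CCc1ccc(OCc2ccccc2)cc1)(C(C)C)C(C)C
F11 | step 4 | 2-[4-(benzyloxy)benzyl]-5-{2-[2-(benzyloxy)phenyl]ethyl}-3-[(triisopropylsilyl)oxy]phenol | CC(C)[Si](Oc1cc(CCc2ccccc2OCc2ccccc2)cc(O)c1Cc1ccc(OCc2ccccc2)cc1)(C(C)C)C(C)C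
F12 | step 4 | {2-[4-(benzyloxy)benzyl]-5-{2-[2-(benzyloxy)phenyl]ethyl}-3-methoxyphenoxy}tri(propan-2-yl)silane | CC(C)[Si](Oc1cc(CCc2ccccc2OCc2ccccc2)cc(OC)c1Cc1ccc(OCc2ccccc2)cc1)(C(C)C)C(C)C
F13 | step 3 | N,N-dimethylketeniminium trifluoromethanesulfonate | C=C=[N+](C)C.[O-]S(=O)(=O)C(F)(F)F
F14 | step 3 | N-(3-{2-[2-(benzyloxy)phenyl]ethyl}cyclobut-2-en-1-ylidene)-N-methylmethanaminium trifluoromethanesulfonate | C[N+](C)=C1C=C(CCc2ccccc2OCc2ccccc2)C1.[O-]S(=O)(=O)C(F)(F)F
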